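**Retrosynthetic overview**

1. Target 18 ⇐ 17 (removal of the MOM ethers) ⇐ 16 (C4 alcohol to ketone). Rings A and B are bought; ring C is the only ring made and is formed in step 9.
2. Feature used: in ring C the ether oxygen O1 joins the stereocentre C2 to the aromatic carbon C8a of ring A. Ring C is therefore closed at O1–C8a by copper-catalysed O-arylation of bromo diol 15, with the C2–O bond already in place and no 2'-hydroxychalcone on the path.
3. 15 ⇐ hydroxyl-directed anti reduction of (S)-hydroxy ketone 14 ⇐ catalyst-controlled transfer hydrogenation of the ring B carbonyl of diketone 13. This sets C2 and is preferred to a chiral boron enolate aldol, whose enantioselectivity with methyl ketones is usually moderate.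
4. 13 ⇐ aldol addition (C3–C4 bond) of ring B methyl ketone 10 to ring A aldehyde 4, then oxidation.
5. 4 ⇐ 5-bromoresorcinol 1 (formylation, MOM ethers); 10 ⇐ 3'-bromo-4'-methoxyacetophenone 5 and prenyl bromide 7.

Key step: step 9

Remark: ketone 5 is taken as commercially available. Either C4 epimer would serve, because C4 becomes the ketone in step 10; the anti (1S,3S) diol is made so that every intermediate is a single stereoisomer.

**Route**

Step 1
Reactants: 1 5-bromoresorcinol
Product: 3 2-bromo-4,6-dihydroxybenzaldehyde, via iminium chloride 2 (not isolated)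
Conditions: POCl3, DMF, MeCN, 0 °C to rt; then H2O, 50 °C
Reagents that add atoms: N,N-dimethylformamide CN(C)C=O (the formyl carbon); water O (the carbonyl oxygen)
Why: Vilsmeier–Haack formylation of an activated resorcinol, which should take place at the ring carbon para to one hydroxyl and ortho to the other (the site next to bromine, as orcinol gives orcylaldehyde) and not at the more crowded carbon between the two hydroxyls, the iminium salt 2 being hydrolysed on warming with water.

Step 2
Reactants: 3 2-bromo-4,6-dihydroxybenzaldehyde
Product: 4 2-bromo-4,6-bis(methoxymethoxy)benzaldehyde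
Conditions: NaH, MOMCl, DMF, 0 °C to rt
Reagents that add atoms: chloromethyl methyl ether COCCl
Why: Williamson O-alkylation of both sodium phenoxides, the strong base ensuring that the hydroxyl hydrogen-bonded to the aldehyde is alkylated as well.

Step 3
Reactants: 5 1-(3-bromo-4-methoxyphenyl)ethanone
Product: 6 2-(3-bromo-4-methoxyphenyl)-2-methyl-1,3-dioxolane
Conditions: HOCH2CH2OH, p-TsOH·H2O (cat.), toluene, reflux (Dean–Stark)
Reagents that add atoms: ethylene glycol OCCO
Why: acid-catalysed ketalisation driven by azeotropic removal of water, which masks the ketone against the organolithium of step 4.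

Step 4
Reactants: 6 2-(3-bromo-4-methoxyphenyl)-2-methyl-1,3-dioxolane; 7 prenyl bromide (1-bromo-3-methylbut-2-ene)
Product: 10 1-[4-methoxy-3-(3-methylbut-2-en-1-yl)phenyl]ethanone, via aryllithium 8 (not isolated), via prenylated dioxolane 9 (not isolated)
Conditions: n-BuLi, THF, −78 °C; CuBr·SMe2 (10 mol %), 7, −78 to 0 °C; then 2 M aq. HCl, THF, rt
Reagents that add atoms: water O (the carbonyl oxygen on ketal hydrolysis)
Why: bromine–lithium exchange gives aryllithium 8 without harm to the ketal, copper-catalysed allylic substitution on prenyl bromide should take place at the unhindered primary carbon (SN2 sense, the tertiary terminus being shielded) to give 9, and the acidic work-up hydrolyses the dioxolane.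

Step 5
Reactants: 10 1-[4-methoxy-3-(3-methylbut-2-en-1-yl)phenyl]ethanone; 4 2-bromo-4,6-bis(methoxymethoxy)benzaldehyde
Product: 12 rac-3-[2-bromo-4,6-bis(methoxymethoxy)phenyl]-3-hydroxy-1-[4-methoxy-3-(3-methylbut-2-en-1-yl)phenyl]propan-1-one, via lithium enolate 11 (not isolated)
Conditions: LDA, THF, −78 °C; then 4, −78 °C; AcOH, −78 °C (crude product taken on)
Reagents that add atoms: none
Why: directed aldol addition of the preformed lithium enolate of a methyl ketone to a non-enolisable aldehyde (LDA leaves the aryl bromide alone) forms the C3–C4 bond; the carbinol is formed racemic and is erased in step 6.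

Step 6
Reactants: 12 racemic aldol adduct
Product: 13 1-[2-bromo-4,6-bis(methoxymethoxy)phenyl]-3-[4-methoxy-3-(3-methylbut-2-en-1-yl)phenyl]propane-1,3-dione
Conditions: Dess–Martin periodinane, pyridine, CH2Cl2, 0 °C to rt
Reagents that add atoms: none
Why: Dess–Martin oxidation of a secondary benzylic alcohol to the 1,3-diketone (held largely as its chelated enol) under pyridine-buffered, near-neutral conditions that should spare the MOM ethers and the prenyl olefin.

Step 7
Reactants: 13 the 1,3-diketone
Product: 14 (3S)-1-[2-bromo-4,6-bis(methoxymethoxy)phenyl]-3-hydroxy-3-[4-methoxy-3-(3-methylbut-2-en-1-yl)phenyl]propan-1-one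
Conditions: RuCl(p-cymene)[(S,S)-TsDPEN] (2 mol %), HCO2H/Et3N (5:2), EtOAc, 30 °C
Reagents that add atoms: none
Why: Noyori asymmetric transfer hydrogenation, in which the ruthenium hydride/N–H pair reduces the unhindered ring B aryl ketone through the six-membered transition state with the aryl group in the CH/π-favoured position, so that the (S,S)-ligand should give the S carbinol (the sense in which acetophenone gives (S)-1-phenylethanol), while the ring A carbonyl, twisted out of conjugation and flanked by Br and OMOM, should stay; this sets C2 of the target.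

Step 8
Reactants: 14 the (3S)-hydroxy ketone
Product: 15 (1S,3S)-1-[2-bromo-4,6-bis(methoxymethoxy)phenyl]-3-[4-methoxy-3-(3-methylbut-2-en-1-yl)phenyl]propane-1,3-diol
Conditions: Me4NBH(OAc)3, MeCN/AcOH (1:1), −30 to −20 °C
Reagents that add atoms: none
Why: Evans–Saksena hydroxyl-directed reduction, in which the C3 hydroxyl exchanges onto boron and delivers hydride within a chair-like six-membered transition state, which should give the 1,3-anti diol and thus the 1S configuration.

Step 9
Reactants: 15 the (1S,3S)-bromo diol
Product: 16 (2S,4S)-5,7-bis(methoxymethoxy)-4'-methoxy-3'-(3-methylbut-2-en-1-yl)flavan-4-ol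
Conditions: CuI (10 mol %), 3,4,7,8-tetramethyl-1,10-phenanthroline (20 mol %), Cs2CO3, degassed toluene (0.02 M), 110 °C, argon
Reagents that add atoms: none
Why: Ullmann-type copper-catalysed C–O coupling: Cs2CO3 forms the alkoxide of the C2 carbinol (C3 of 15), which binds phenanthroline-ligated monovalent copper, the metal then activates the C8a–Br bond (oxidative addition to an aryl trivalent-copper alkoxide) and reductive elimination gives the aryl ether O1–C8a. The closest known reaction type is the copper-catalysed intramolecular O-arylation of secondary benzylic alcohols by ortho-tethered aryl bromides, which gives chromans and 2-arylchromans. Ring C closes as a six-membered ring in a 6-exo sense at the aryl carbon, by way of a seven-membered cupracycle. No stereocentre is formed; the C2–O bond is never broken, so 3S of 15 should become 2S of 16 with retention, and with C4 at the alcohol level there is no carbonyl through which the carbonate base could bring about retro-aldol cleavage or β-elimination. The step needs a choice between the two hydroxyls, which ring size secures (the C4 hydroxyl could reach C8a only by forming a four-membered benzoxete), and a C–Br bond that is not deactivated, which holds because both OMOM groups stand meta to C8a. Dilution holds back intermolecular etherification and exclusion of air holds back copper-mediated oxidation of the benzylic alkoxides.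

Step 10
Reactants: 16 the (2S,4S)-flavan-4-ol
Product: 17 (2S)-5,7-bis(methoxymethoxy)-4'-methoxy-3'-(3-methylbut-2-en-1-yl)flavanone
Conditions: Dess–Martin periodinane, pyridine, CH2Cl2, 0 °C to rt
Reagents that add atoms: none
Why: Dess–Martin oxidation of the benzylic C4 alcohol to the aryl ketone under buffered conditions without strong base, so that the flavanone should not open to the chalcone by E1cB elimination and C2 keeps its configuration.

Step 11
Reactants: 17 the bis-MOM flavanone
Product: 18 4'-O-methyllicoflavanone, (2S)-5,7-dihydroxy-4'-methoxy-3'-(3-methylbut-2-en-1-yl)flavanone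
Conditions: 3 M aq. HCl/MeOH (1:5), 45 °C
Reagents that add atoms: none
Why: acid-catalysed acetal exchange of the two aryl MOM ethers with methanol; the prenyl group has no free ortho phenol onto which it could cyclise, and the ring opening that racemises flavanones is mainly base-mediated, so C2 should hold.

**Compound list**

1 | 5-bromoresorcinol | Oc1cc(O)cc(Br)c1 | starting material
2 | N-[(2-bromo-4,6-dihydroxyphenyl)methylidene]-N-methylmethanaminium chloride | C[N+](C)=Cc1c(O)cc(O)cc1Br.[Cl-] | intermediate
3 | 2-bromo-4,6-dihydroxybenzaldehyde | O=Cc1c(O)cc(O)cc1Br | intermediate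
4 | 2-bromo-4,6-bis(methoxymethoxy)benzaldehyde | O=Cc1c(OCOC)cc(OCOC)cc1Br | intermediate
5 | 1-(3-bromo-4-methoxyphenyl)ethanone | CC(=O)c1ccc(OC)c(Br)c1 | starting material
6 | 2-(3-bromo-4-methoxyphenyl)-2-methyl-1,3-dioxolane | COc1ccc(C2(C)OCCO2)cc1Br | intermediate
7 | prenyl bromide (1-bromo-3-methylbut-2-ene) | CC(C)=CCBr | starting material
8 | [2-methoxy-5-(2-methyl-1,3-dioxolan-2-yl)phenyl]lithium | [Li]c1cc(C2(C)OCCO2)ccc1OC | intermediate
9 | 2-[4-methoxy-3-(3-methylbut-2-en-1-yl)phenyl]-2-methyl-1,3-dioxolane | COc1ccc(C2(C)OCCO2)cc1CC=C(C)C | intermediate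
10 | 1-[4-methoxy-3-(3-methylbut-2-en-1-yl)phenyl]ethanone | CC(=O)c1ccc(OC)c(CC=C(C)C)c1 | intermediate
11 | lithium enolate of 10 | [Li]OC(=C)c1ccc(OC)c(CC=C(C)C)c1 | intermediate
12 | rac-3-[2-bromo-4,6-bis(methoxymethoxy)phenyl]-3-hydroxy-1-[4-methoxy-3-(3-methylbut-2-en-1-yl)phenyl]propan-1-one | COc1ccc(C(=O)CC(O)c2c(OCOC)cc(OCOC)cc2Br)cc1CC=C(C)C | intermediate
13 | 1-[2-bromo-4,6-bis(methoxymethoxy)phenyl]-3-[4-methoxy-3-(3-methylbut-2-en-1-yl)phenyl]propane-1,3-dione | COc1ccc(C(=O)CC(=O)c2c(OCOC)cc(OCOC)cc2Br)cc1CC=C(C)C | intermediate
14 | (3S)-1-[2-bromo-4,6-bis(methoxymethoxy)phenyl]-3-hydroxy-3-[4-methoxy-3-(3-methylbut-2-en-1-yl)phenyl]propan-1-one | COc1ccc([C@@H](O)CC(=O)c2c(OCOC)cc(OCOC)cc2Br)cc1CC=C(C)C | intermediate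
15 | (1S,3S)-1-[2-bromo-4,6-bis(methoxymethoxy)phenyl]-3-[4-methoxy-3-(3-methylbut-2-en-1-yl)phenyl]propane-1,3-diol | COc1ccc([C@@H](O)C[C@H](O)c2c(OCOC)cc(OCOC)cc2Br)cc1CC=C(C)C | intermediate
16 | (2S,4S)-5,7-bis(methoxymethoxy)-4'-methoxy-3'-(3-methylbut-2-en-1-yl)flavan-4-ol | COc1ccc([C@@H]2C[C@H](O)c3c(OCOC)cc(OCOC)cc3O2)cc1CC=C(C)C | intermediate
17 | (2S)-5,7-bis(methoxymethoxy)-4'-methoxy-3'-(3-methylbut-2-en-1-yl)flavanone | COc1ccc([C@@H]2CC(=O)c3c(OCOC)cc(OCOC)cc3O2)cc1CC=C(C)C | intermediate
18 | 4'-O-methyllicoflavanone, (2S)-5,7-dihydroxy-4'-methoxy-3'-(3-methylbut-2-en-1-yl)flavanone | COc1ccc([C@@H]2CC(=O)c3c(O)cc(O)cc3O2)cc1CC=C(C)C | target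

**Step count**

Total: 11 steps. Longest linear sequence: 9 steps (steps 1, 2, 5–11 from 1; equally steps 3, 4, 5–11 from 5).

**Steps most likely to fail**

Step 9 (ring closure). The C–O bond formation at the secondary benzylic alkoxide may be slow, so that reduction of the C–Br bond (β-hydride loss from the copper alkoxide) or oxidation of a carbinol overtakes it. Fallback: set out from 15 and make the same O1–C8a bond in a different catalytic manifold, a Buchwald–Hartwig-type etherification on zerovalent palladium (Pd(OAc)2, 2-(di-tert-butylphosphino)-1,1'-binaphthyl, Cs2CO3, toluene, 60–70 °C). Oxidative addition of the aryl bromide, alkoxide ligation and C–O reductive elimination driven by the bulky phosphine should run at lower temperature and again leave the C2–O bond untouched. It comes back to the route at 16 and makes no new compound (F0).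

Step 7 (transfer hydrogenation). Hydride transfer may go to the wrong carbonyl or to both, turnover may stall because the chelated enol binds ruthenium, or the enantioselectivity may erode. Fallback: set out from 12, which holds the ring B carbonyl as the only ketone, and avoid the diketone altogether. The same catalyst (RuCl(p-cymene)[(S,S)-TsDPEN], HCO2H/Et3N) should reduce 12 under catalyst control to the pair of C1-epimeric (3S)-diols F1 (15 and its C1 epimer). Both epimers are cyclised under the conditions of step 9 to the C4-epimeric (2S)-flavan-4-ols F2 and oxidised under the conditions of step 10. The epimers converge there, so the fallback comes back to the route at 17.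

Step 8 (anti reduction). Internal hydride delivery to a carbonyl that is shielded on both faces by Br and OMOM may be slow or unselective. Fallback: set out from 14 and use a chelate with external hydride, the Narasaka–Prasad reduction (Et2BOMe, NaBH4, THF/MeOH, −78 °C), which should give the (1R,3S)-syn diol F3. The conditions of step 9 should close it to the (2S,4R)-flavan-4-ol F4, and the conditions of step 10 oxidise this to the same ketone, so the fallback comes back to the route at 17.

**Further compounds**

F0 | step 9 | none | none
F1 | step 7 | (3S)-1-[2-bromo-4,6-bis(methoxymethoxy)phenyl]-3-[4-methoxy-3-(3-methylbut-2-en-1-yl)phenyl]propane-1,3-diol, both C1 epimers | COc1ccc([C@@H](O)CC(O)c2c(OCOC)cc(OCOC)cc2Br)cc1CC=C(C)C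
F2 | step 7 | (2S)-5,7-bis(methoxymethoxy)-4'-methoxy-3'-(3-methylbut-2-en-1-yl)flavan-4-ol, both C4 epimers | COc1ccc([C@@H]2CC(O)c3c(OCOC)cc(OCOC)cc3O2)cc1CC=C(C)C
F3 | step 8 | (1R,3S)-1-[2-bromo-4,6-bis(methoxymethoxy)phenyl]-3-[4-methoxy-3-(3-methylbut-2-en-1-yl)phenyl]propane-1,3-diol | COc1ccc([C@@H](O)C[C@@H](O)c2c(OCOC)cc(OCOC)cc2Br)cc1CC=C(C)C
F4 | step 8 | (2S,4R)-5,7-bis(methoxymethoxy)-4'-methoxy-3'-(3-methylbut-2-en-1-yl)flavan-4-ol | COc1ccc([C@@H]2C[C@@H](O)c3c(OCOC)cc(OCOC)cc3O2)cc1CC=C(C)C
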